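## Retrosynthetic overview
1. The oxirane is made last, by oxygen-atom transfer to the C8=C9 alkene of the fully acylated 8,9-dehydrothymol triester. This copies the presumed oxygenase step, and a chiral nonheme iron/H2O2 catalyst sets C8 with no directing hydroxyl.
2. The triester alkene is cut at the aryl–C8 bond (Stille) into an aryl iodide diester and 2-(tributylstannyl)allyl acetate, made from propargyl acetate, so the C10 acetate arrives ready-made.
3. The aryl iodide diester comes from phenol angeloylation, preceded by Mitsunobu esterification of 5-(hydroxymethyl)-2-iodophenol with (R)-2-methylbutanoic acid, which brings in C2'.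
4. Ring order: the benzene ring is bought and the oxirane is formed in the final step. No protecting groups are used.

Assumption (supply): the iodophenol, (R)-2-methylbutanoic acid as the single enantiomer, angelic acid and propargyl acetate are bought. The iron catalyst is made beforehand from its ligand and Fe(OTf)2(MeCN)2 and is not counted as a step.

Assumption (sense of induction): the route is written for the pair of catalyst and isoleucine co-ligand enantiomers that delivers the (R)-epoxide. This is checked on the first run by HPLC against a reference sample from the tartrate route given at the end.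

Abbreviation: Me2N-PDP = C2-symmetric 1,1'-bis{[4-(dimethylamino)pyridin-2-yl]methyl}-2,2'-bipyrrolidine.

## Route

Step 1
Reactants: 1 5-(hydroxymethyl)-2-iodophenol; 2 (R)-2-methylbutanoic acid
Product: 3 (3-hydroxy-4-iodophenyl)methyl (2R)-2-methylbutanoate
Conditions: PPh3 (1.2 equiv), DIAD (1.2 equiv, added last), THF, 0 °C to rt, 3 h
Reagents that add atoms: none
Why: Mitsunobu esterification, in which only the primary benzylic alcohol becomes an oxyphosphonium leaving group and the carboxylate of 2 (pKa near 5) outcompetes the far less acidic phenol (pKa near 9) as nucleophile, so the phenol stays free, and because the acid is never activated at its carbonyl the (R) centre brought in by 2 cannot racemise.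

Step 2
Reactants: 3 (3-hydroxy-4-iodophenyl)methyl (2R)-2-methylbutanoate; 4 angelic acid
Product: 6 2-iodo-5-({[(2R)-2-methylbutanoyl]oxy}methyl)phenyl (Z)-2-methylbut-2-enoate, via angelic trichlorobenzoic anhydride 5 (not isolated)
Conditions: 4, 2,4,6-trichlorobenzoyl chloride (1.1 equiv), Et3N (1.2 equiv), toluene, 0 °C to rt, 1 h; then 3, Et3N (1.5 equiv), rt, 6 h; no DMAP
Reagents that add atoms: none
Why: Yamaguchi-type mixed-anhydride acylation, in which the phenoxide–triethylammonium pair attacks the open angeloyl carbonyl of 5 rather than the carbonyl flanked by two ortho chlorines, and leaving out any nucleophilic catalyst closes the conjugate addition–elimination path that turns angelates into tiglates, so the Z geometry of 4 is kept and no stereocentre is touched.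

Step 3
Reactants: 7 prop-2-yn-1-yl acetate (propargyl acetate)
Product: 8 2-(tributylstannyl)prop-2-en-1-yl acetate
Conditions: Bu3SnH (1.3 equiv), Mo(CO)3(CNtBu)3 (2 mol%), hydroquinone (10 mol%), THF, 55 °C, 12 h
Reagents that add atoms: tributyltin hydride, CCCC[SnH](CCCC)CCCC
Why: Molybdenum-catalysed hydrostannation, a syn H–Sn addition that places tin on the internal alkyne carbon next to the electron-withdrawing acetoxymethyl group while hydroquinone suppresses the radical chain leading to terminal stannanes, and no stereocentre is formed.

Step 4
Reactants: 6 2-iodo-5-({[(2R)-2-methylbutanoyl]oxy}methyl)phenyl (Z)-2-methylbut-2-enoate; 8 2-(tributylstannyl)prop-2-en-1-yl acetate (1.15 equiv)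
Product: 9 2-[3-(acetyloxy)prop-1-en-2-yl]-5-({[(2R)-2-methylbutanoyl]oxy}methyl)phenyl (Z)-2-methylbut-2-enoate
Conditions: Pd2(dba)3·CHCl3 (2.5 mol%), AsPh3 (20 mol%), NMP, 50 °C, 8–12 h, stopped when 6 is consumed
Reagents that add atoms: none
Why: Stille cross-coupling with a weakly donating ligand, in which zerovalent palladium inserts into the carbon–iodine bond much faster than it ionises an allylic acetate and AsPh3 speeds transmetalation of the hindered vinylstannane, while the neutral, base-free and copper-free medium spares the aryl angelate and both alkyl esters and avoids β-acetoxy elimination, with no stereocentre formed and C2' and the Z alkene untouched.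

Step 5
Reactants: 9 2-[3-(acetyloxy)prop-1-en-2-yl]-5-({[(2R)-2-methylbutanoyl]oxy}methyl)phenyl (Z)-2-methylbut-2-enoate
Product: 10 target CNP0256757.1 = 2-[(2R)-2-(acetoxymethyl)oxiran-2-yl]-5-({[(2R)-2-methylbutanoyl]oxy}methyl)phenyl (Z)-2-methylbut-2-enoate
Conditions: [Fe(OTf)2(Me2N-PDP)] (2 mol%; ligand enantiomer chosen for the 8R epoxide), N-(1,8-naphthaloyl)isoleucine (3 mol%; enantiomer matched to the iron complex), 30% aq H2O2 (1.3 equiv, syringe pump, 30 min), MeCN, −30 °C; chromatography on Et3N-washed silica
Reagents that add atoms: hydrogen peroxide, OO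
Why: Bioinspired nonheme-iron asymmetric epoxidation of an α-substituted styrene, in which carboxylic-acid-assisted O–O heterolysis at divalent iron gives an electrophilic pentavalent iron-oxo carboxylate that transfers oxygen in a concerted way to the more electron-rich 1,1-disubstituted C8=C9 alkene rather than to the ester-conjugated angelate alkene, and the pocket built by the bipyrrolidine backbone and the amino-acid co-ligand tells aryl from CH2OAc so that C8 is set as R under catalyst control while all three esters and C2' are inert at −30 °C.

## Compound list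
1 | 5-(hydroxymethyl)-2-iodophenol | OCc1ccc(I)c(O)c1 | starting material
2 | (R)-2-methylbutanoic acid | CC[C@@H](C)C(=O)O | starting material
3 | (3-hydroxy-4-iodophenyl)methyl (2R)-2-methylbutanoate | CC[C@@H](C)C(=O)OCc1ccc(I)c(O)c1 | intermediate
4 | angelic acid = (Z)-2-methylbut-2-enoic acid | C/C=C(/C)C(=O)O | starting material
5 | (Z)-2-methylbut-2-enoic 2,4,6-trichlorobenzoic anhydride (not isolated) | C/C=C(/C)C(=O)OC(=O)c1c(Cl)cc(Cl)cc1Cl | intermediate
6 | 2-iodo-5-({[(2R)-2-methylbutanoyl]oxy}methyl)phenyl (Z)-2-methylbut-2-enoate | C/C=C(/C)C(=O)Oc1cc(COC(=O)[C@H](C)CC)ccc1I | intermediate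
7 | prop-2-yn-1-yl acetate | C#CCOC(C)=O | starting material
8 | 2-(tributylstannyl)prop-2-en-1-yl acetate | C=C(COC(C)=O)[Sn](CCCC)(CCCC)CCCC | intermediate
9 | 10-acetoxy-8,9-dehydrothymol 3-O-angelate 7-O-[(R)-2-methylbutanoate] | C/C=C(/C)C(=O)Oc1cc(COC(=O)[C@H](C)CC)ccc1C(=C)COC(C)=O | intermediate
10 | CNP0256757.1, (8R,2'R)-10-acetoxy-8,9-epoxythymol 3-O-angelate 7-O-(2-methylbutanoate) | C/C=C(/C)C(=O)Oc1cc(COC(=O)[C@H](C)CC)ccc1[C@]1(COC(C)=O)CO1 | target

## Step count and risks
Total steps: 5. Longest linear sequence: 4 (1 → 3 → 6 → 9 → 10, that is steps 1, 2, 4 and 5). Step 3 is a one-step side branch.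

**Step 5 (highest risk).**
- The ortho acyloxy group twists the arene out of conjugation, and CH2OAc is a new α-substituent for this catalyst class. The ee may therefore fall below the 85–95% seen with α-alkylstyrenes.
- The sense of induction has to be established on the first run, and the cis-configured angelate alkene may take up some oxygen.
- The C8 epimer is a diastereomer of 10 and can be trimmed by HPLC, but not if selectivity is poor.
- The fallback replaces non-directed catalyst control by hydroxyl direction. It sets out from 6 and comes back at 10.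
- Propargyl alcohol is hydrostannylated as in step 3 to 2-(tributylstannyl)prop-2-en-1-ol F1. This is coupled with 6 under the step 4 conditions to the free allylic alcohol F2.
- Katsuki–Sharpless epoxidation (Ti(OiPr)4, L-(+)-diethyl tartrate, tBuOOH, 4 Å sieves, CH2Cl2, −20 °C) then gives the (S)-epoxy alcohol F3, whose sense follows the secure tartrate rule.
- Ac2O/pyridine at 0 °C gives 10. The spatial arrangement is unchanged; the descriptor goes from S to R only because CH2OAc outranks the ring CH2.
- The price is two more steps, and the aryl angelate is exposed to a neighbouring free hydroxyl and to a titanium alkoxide.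

**Step 4.**
- Zerovalent palladium may ionise the allylic acetate of 8 or 9 and couple it with the stannane. The α-substituted stannane may also transmetalate slowly or give cine substitution.
- The coupling cannot be moved ahead of step 2, because a free ortho phenol would close onto the π-allyl complex to give a benzofuran.
- The fallback brings in C10–O after the carbon–carbon bond. It sets out from 6 and comes back at 9.
- Suzuki–Miyaura coupling of 6 with isopropenylboronic acid pinacol ester (Pd(OAc)2, SPhos, anhydrous K3PO4, toluene, 60 °C) gives the 8,9-dehydrothymol diester F4, which carries no allylic leaving group.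
- Ionic ene-type allylic bromination (NBS, Yb(OTf)3 and Me3SiCl at 5 mol% each, CH2Cl2/THF, rt) gives the 2-arylallyl bromide F5.
- KOAc with 18-crown-6 in MeCN at rt then gives 9.

**Step 2.**
- The angeloyl unit may isomerise to tigloyl during activation, or the phenoxide may attack the wrong carbonyl of 5.
- The fallback builds the Z alkene on the ester instead of transferring it. It sets out from 3 and comes back at 6.
- The phenol is acylated with 2-[bis(2,2,2-trifluoroethoxy)phosphoryl]propanoic acid (EDC·HCl, DMAP 5 mol%, CH2Cl2, 0 °C) to the aryl phosphonopropanoate F6.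
- Still–Gennari olefination (KHMDS 1.0 equiv, 18-crown-6, THF, −78 °C, then acetaldehyde) gives the Z-trisubstituted enoate 6. The single equivalent of base is consumed by the far more acidic phosphonate position, so C2' is not epimerised.

## Further compounds
F1 | step 5 | 2-(tributylstannyl)prop-2-en-1-ol | C=C(CO)[Sn](CCCC)(CCCC)CCCC
F2 | step 5 | 2-(3-hydroxyprop-1-en-2-yl)-5-({[(2R)-2-methylbutanoyl]oxy}methyl)phenyl (Z)-2-methylbut-2-enoate | C/C=C(/C)C(=O)Oc1cc(COC(=O)[C@H](C)CC)ccc1C(=C)CO
F3 | step 5 | 2-[(2S)-2-(hydroxymethyl)oxiran-2-yl]-5-({[(2R)-2-methylbutanoyl]oxy}methyl)phenyl (Z)-2-methylbut-2-enoate | C/C=C(/C)C(=O)Oc1cc(COC(=O)[C@H](C)CC)ccc1[C@]1(CO)CO1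
F4 | step 4 | 5-({[(2R)-2-methylbutanoyl]oxy}methyl)-2-(prop-1-en-2-yl)phenyl (Z)-2-methylbut-2-enoate | C/C=C(/C)C(=O)Oc1cc(COC(=O)[C@H](C)CC)ccc1C(C)=C
F5 | step 4 | 2-(3-bromoprop-1-en-2-yl)-5-({[(2R)-2-methylbutanoyl]oxy}methyl)phenyl (Z)-2-methylbut-2-enoate | C/C=C(/C)C(=O)Oc1cc(COC(=O)[C@H](C)CC)ccc1C(=C)CBr
F6 | step 2 | 2-iodo-5-({[(2R)-2-methylbutanoyl]oxy}methyl)phenyl 2-[bis(2,2,2-trifluoroethoxy)phosphoryl]propanoate (both epimers at the phosphonate carbon) | CC(C(=O)Oc1cc(COC(=O)[C@H](C)CC)ccc1I)P(=O)(OCC(F)(F)F)OCC(F)(F)F
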